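**Plan**

- Numbering used below (germacrane): ring C1–C10, lactone carbons C11 (α), C12 (C=O), C13 (exo-CH2), lactone O on C6, ester O on C8, C14 on C10, C15 on C4.
- Retrosynthesis: cut the C8 ester (invertive Mitsunobu), then the ring bond C7–C8 (intramolecular Nozaki–Hiyama allylation of a C8 aldehyde by a 3-(bromomethyl)butenolide), then the butenolide (C12 from CO, C7≡C11 alkyne), C1=C10 (Horner–Wadsworth–Emmons), C6–C7 (acetylide plus lactone) and C4–C5 (Evans alkylation).
- Forward: the open chain C15/C1–C6 is built linearly, the butenolide ring (O–C6–C7=C11–C12) is formed next, and the ten-membered carbocycle is closed last.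
- Enabling feature: C8–O is homoallylic to the exocyclic C11=C13 bond through C7 (allyl triad C13–C11–C7 of the α-methylene-γ-lactone). A preformed butenolide carrying CH2Br on C11 is therefore an allyl-metal precursor whose γ-carbon is C7, and the lactone regiochemistry (O on C6) is fixed before ring closure.
- Stereochemistry: C4 from the (R)-benzyloxazolidinone; C6 from catalyst-controlled transfer hydrogenation; C1=C10 geometry from the olefination; C7 from attack trans to the C5 branch; C8 from the chair transition state (8α-OH expected), turned into the 8β-ester by the invertive esterification.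

Key step: step 17

Remark: TBS = tert-butyldimethylsilyl, TBDPS = tert-butyldiphenylsilyl; the ring double bond C1=C10 has C2 and C9 cis (CIP descriptor E because C14 outranks C9).

**Step 1**
Reactants: 1 (R)-4-benzyl-1,3-oxazolidin-2-one; 2 hex-5-enoyl chloride
Product: 3 (4R)-4-benzyl-3-(hex-5-enoyl)-1,3-oxazolidin-2-one
Conditions: Et3N, DMAP (cat.), CH2Cl2, 0 °C → rt
Reagents that add atoms: none
Why: DMAP-catalysed N-acylation of the oxazolidinone by the acid chloride; no stereocentre is formed.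

**Step 2**
Reactants: 3 (4R)-4-benzyl-3-(hex-5-enoyl)-1,3-oxazolidin-2-one; 4 tert-butyl bromoacetate
Product: 6 (4R)-4-benzyl-3-[(2S)-2-(2-tert-butoxy-2-oxoethyl)hex-5-enoyl]-1,3-oxazolidin-2-one, via sodium (Z)-enolate 5 (not isolated)
Conditions: NaN(SiMe3)2, THF, −78 °C; then 4, −78 → −40 °C
Reagents that add atoms: none
Why: Evans asymmetric alkylation, in which the chelated (Z)-enolate is alkylated by the reactive α-bromo ester on the face opposite the benzyl group, setting C4 as S.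

**Step 3**
Reactants: 6 (4R)-4-benzyl-3-[(2S)-2-(2-tert-butoxy-2-oxoethyl)hex-5-enoyl]-1,3-oxazolidin-2-one
Product: 8 (4S)-4-(but-3-en-1-yl)oxolan-2-one, via tert-butyl (3S)-3-(hydroxymethyl)hept-6-enoate 7 (not isolated)
Conditions: LiBH4, MeOH (1 equiv), THF, 0 °C; then CF3CO2H, CH2Cl2, 0 °C → rt
Reagents that add atoms: none
Why: LiBH4 cleaves the imide reductively while sparing the tert-butyl ester (auxiliary removal), and acid then closes the γ-lactone with loss of isobutene, leaving C4 untouched.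

**Step 4**
Reactants: 9 tert-butyldimethyl(prop-2-yn-1-yloxy)silane; 8 (4S)-4-(but-3-en-1-yl)oxolan-2-one
Product: 11 (6S)-1-(tert-butyldimethylsilyloxy)-6-(hydroxymethyl)dec-9-en-2-yn-4-one, via lithium acetylide 10 (not isolated)
Conditions: n-BuLi, THF, −78 °C; then 8, −78 °C; aq. NH4Cl
Reagents that add atoms: none
Why: Acylation of an alkynyllithium by a γ-lactone, which stops at the ketone stage because the tetrahedral lithium lactolate is stable at −78 °C.

**Step 5**
Reactants: 11 (6S)-1-(tert-butyldimethylsilyloxy)-6-(hydroxymethyl)dec-9-en-2-yn-4-one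
Product: 12 (6S)-1-(tert-butyldimethylsilyloxy)-6-[(tert-butyldiphenylsilyloxy)methyl]dec-9-en-2-yn-4-one
Conditions: TBDPSCl, Et3N, DMAP (cat.), CH2Cl2, 0 °C → rt
Reagents that add atoms: tert-butyl(chloro)diphenylsilane, CC(C)(C)[Si](Cl)(c1ccccc1)c1ccccc1
Why: Silylation of the primary alcohol traps the open hydroxy-ketone form and uses a non-nucleophilic base so that nothing adds to the ynone.

**Step 6**
Reactants: 12 (6S)-1-(tert-butyldimethylsilyloxy)-6-[(tert-butyldiphenylsilyloxy)methyl]dec-9-en-2-yn-4-one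
Product: 13 (4R,6S)-1-(tert-butyldimethylsilyloxy)-6-[(tert-butyldiphenylsilyloxy)methyl]dec-9-en-2-yn-4-ol
Conditions: RuCl[(R,R)-TsDPEN](p-cymene) (2 mol %), KOH (cat.), i-PrOH, rt
Reagents that add atoms: none
Why: Noyori asymmetric transfer hydrogenation of an alkynyl ketone, in which the alkynyl group takes the place of the aryl group in the CH/π-controlled transition state, so the (R,R)-catalyst should set C6 as R independently of the remote C4 centre.

**Step 7**
Reactants: 13 (4R,6S)-1-(tert-butyldimethylsilyloxy)-6-[(tert-butyldiphenylsilyloxy)methyl]dec-9-en-2-yn-4-ol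
Product: 14 (4S,6R)-9-(tert-butyldimethylsilyloxy)-4-[(tert-butyldiphenylsilyloxy)methyl]-6-hydroxynon-7-ynal
Conditions: OsO4 (2 mol %), NaIO4, 2,6-lutidine, dioxane/H2O, rt
Reagents that add atoms: sodium periodate (oxygen source through catalytic OsO4), [Na+].[O-]I(=O)(=O)=O
Why: Lemieux–Johnson oxidative cleavage, since OsO4 dihydroxylates the terminal alkene far faster than the internal alkyne and periodate cleaves the diol to the C1 aldehyde.

**Step 8**
Reactants: 15 triethyl phosphonoacetate; 16 (2-bromoethoxy)(tert-butyl)dimethylsilane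
Product: 18 ethyl 4-(tert-butyldimethylsilyloxy)-2-(diethoxyphosphoryl)butanoate (racemic), via sodium phosphonoacetate anion 17 (not isolated)
Conditions: NaH, DMF, 0 °C; then 16, NaI (cat.), 60 °C
Reagents that add atoms: none
Why: SN2 C-alkylation of the stabilised phosphonoacetate anion by a primary bromide.

**Step 9**
Reactants: 14 (4S,6R)-9-(tert-butyldimethylsilyloxy)-4-[(tert-butyldiphenylsilyloxy)methyl]-6-hydroxynon-7-ynal; 18 ethyl 4-(tert-butyldimethylsilyloxy)-2-(diethoxyphosphoryl)butanoate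
Product: 19 ethyl (2E,6S,8R)-11-(tert-butyldimethylsilyloxy)-2-[2-(tert-butyldimethylsilyloxy)ethyl]-6-[(tert-butyldiphenylsilyloxy)methyl]-8-hydroxyundec-2-en-9-ynoate
Conditions: LiCl, DBU, MeCN, 0 °C → rt
Reagents that add atoms: none
Why: Horner–Wadsworth–Emmons olefination under Masamune–Roush conditions, in which the α-substituted phosphonoacetate should give the (E)-enoate (ester trans to the chain) and so place C9 cis to C2 as the ring requires; the free secondary alcohol is tolerated.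

**Step 10**
Reactants: 19 ethyl (2E,6S,8R)-11-(tert-butyldimethylsilyloxy)-2-[2-(tert-butyldimethylsilyloxy)ethyl]-6-[(tert-butyldiphenylsilyloxy)methyl]-8-hydroxyundec-2-en-9-ynoate
Product: 20 (2E,6S,8R)-11-(tert-butyldimethylsilyloxy)-2-[2-(tert-butyldimethylsilyloxy)ethyl]-6-[(tert-butyldiphenylsilyloxy)methyl]undec-2-en-9-yne-1,8-diol
Conditions: i-Bu2AlH, CH2Cl2, −78 °C; Rochelle salt work-up
Reagents that add atoms: none
Why: 1,2-Reduction of the conjugated ester to the allylic alcohol (C14) by i-Bu2AlH, with alkyne and silyl ethers inert at low temperature.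

**Step 11**
Reactants: 20 (2E,6S,8R)-11-(tert-butyldimethylsilyloxy)-2-[2-(tert-butyldimethylsilyloxy)ethyl]-6-[(tert-butyldiphenylsilyloxy)methyl]undec-2-en-9-yne-1,8-diol
Product: 21 (2E,6S,8R)-1-(tert-butyldiphenylsilyloxy)-11-(tert-butyldimethylsilyloxy)-2-[2-(tert-butyldimethylsilyloxy)ethyl]-6-[(tert-butyldiphenylsilyloxy)methyl]undec-2-en-9-yn-8-ol
Conditions: TBDPSCl, imidazole, CH2Cl2, −20 → 0 °C
Reagents that add atoms: tert-butyl(chloro)diphenylsilane, CC(C)(C)[Si](Cl)(c1ccccc1)c1ccccc1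
Why: Selective silylation of the primary allylic alcohol over the secondary propargylic alcohol by the bulky silyl chloride.

**Step 12**
Reactants: 21 (2E,6S,8R)-1-(tert-butyldiphenylsilyloxy)-11-(tert-butyldimethylsilyloxy)-2-[2-(tert-butyldimethylsilyloxy)ethyl]-6-[(tert-butyldiphenylsilyloxy)methyl]undec-2-en-9-yn-8-ol
Product: 23 (2E,6S,8R,9Z)-1-(tert-butyldiphenylsilyloxy)-11-(tert-butyldimethylsilyloxy)-2-[2-(tert-butyldimethylsilyloxy)ethyl]-6-[(tert-butyldiphenylsilyloxy)methyl]-10-iodoundeca-2,9-dien-8-ol, via cyclic vinylalanate 22 (not isolated)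
Conditions: NaAlH2(OCH2CH2OMe)2 (Red-Al), THF, 0 °C → rt; then I2, THF, −78 °C
Reagents that add atoms: iodine, [I][I]
Why: Hydroxyl-directed trans-hydroalumination of the propargylic alcohol puts aluminium on the distal alkyne carbon (C11) through a five-membered alkoxyaluminate, and iodinolysis with retention gives the (Z)-iodoalkene with iodine cis to C6.

**Step 13**
Reactants: 23 (2E,6S,8R,9Z)-1-(tert-butyldiphenylsilyloxy)-11-(tert-butyldimethylsilyloxy)-2-[2-(tert-butyldimethylsilyloxy)ethyl]-6-[(tert-butyldiphenylsilyloxy)methyl]-10-iodoundeca-2,9-dien-8-ol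
Product: 24 (5R)-3-[(tert-butyldimethylsilyloxy)methyl]-5-[(2S,5E)-8-(tert-butyldimethylsilyloxy)-2,6-bis[(tert-butyldiphenylsilyloxy)methyl]oct-5-en-1-yl]furan-2(5H)-one
Conditions: Pd(PPh3)4 (5 mol %), CO (1 atm), K2CO3, THF, 45 °C
Reagents that add atoms: carbon monoxide, [C-]#[O+]
Why: Palladium-catalysed carbonylative lactonisation (oxidative addition, CO insertion, capture of the acylpalladium by the cis hydroxyl) closes the butenolide and supplies C12 without touching C6.

**Step 14**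
Reactants: 24 (5R)-3-[(tert-butyldimethylsilyloxy)methyl]-5-[(2S,5E)-8-(tert-butyldimethylsilyloxy)-2,6-bis[(tert-butyldiphenylsilyloxy)methyl]oct-5-en-1-yl]furan-2(5H)-one
Product: 25 (5R)-3-(hydroxymethyl)-5-[(2S,5E)-8-hydroxy-2,6-bis[(tert-butyldiphenylsilyloxy)methyl]oct-5-en-1-yl]furan-2(5H)-one
Conditions: camphorsulfonic acid (cat.), MeOH/CH2Cl2, 0 °C
Reagents that add atoms: none
Why: Acid-catalysed methanolysis removes the two primary TBS ethers much faster than the TBDPS ethers (selective desilylation).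

**Step 15**
Reactants: 25 (5R)-3-(hydroxymethyl)-5-[(2S,5E)-8-hydroxy-2,6-bis[(tert-butyldiphenylsilyloxy)methyl]oct-5-en-1-yl]furan-2(5H)-one
Product: 26 (5R)-3-(bromomethyl)-5-[(2S,5E)-8-hydroxy-2,6-bis[(tert-butyldiphenylsilyloxy)methyl]oct-5-en-1-yl]furan-2(5H)-one
Conditions: N-bromosuccinimide, Me2S, CH2Cl2, −30 → 0 °C
Reagents that add atoms: N-bromosuccinimide, O=C1CCC(=O)N1Br
Why: Corey–Kim-type halogenation, in which only the allylic alkoxysulfonium (C13) is displaced by bromide while that of the saturated primary alcohol (C8) reverts to the alcohol on work-up.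

**Step 16**
Reactants: 26 (5R)-3-(bromomethyl)-5-[(2S,5E)-8-hydroxy-2,6-bis[(tert-butyldiphenylsilyloxy)methyl]oct-5-en-1-yl]furan-2(5H)-one
Product: 27 (3E,7S)-8-[(2R)-4-(bromomethyl)-5-oxo-2,5-dihydrofuran-2-yl]-3,7-bis[(tert-butyldiphenylsilyloxy)methyl]oct-3-enal
Conditions: Dess–Martin periodinane, NaHCO3, CH2Cl2, 0 °C; used at once
Reagents that add atoms: none
Why: Buffered Dess–Martin oxidation gives the β,γ-unsaturated aldehyde without base-induced conjugation and leaves the allylic bromide intact.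

**Step 17**
Reactants: 27 (3E,7S)-8-[(2R)-4-(bromomethyl)-5-oxo-2,5-dihydrofuran-2-yl]-3,7-bis[(tert-butyldiphenylsilyloxy)methyl]oct-3-enal
Product: 29 (4S,6R,7R,8S)-14,15-bis(tert-butyldiphenylsilyloxy)-8-hydroxygermacra-1(10),11(13)-dien-12,6-olide (8α-OH), via allylchromium dichloride 28 (not isolated)
Conditions: CrCl2 (10 equiv), THF, rt, slow addition of 27 (final ca. 2 mM)
Reagents that add atoms: none
Why: Two equivalents of CrCl2 (divalent chromium) insert into the allylic C–Br bond to give allylchromium 28 (trivalent chromium), which adds through its γ-carbon C7 to the tethered C8 aldehyde in a six-membered chair transition state (Cr–C13–C11=C7···C8=O), the double bond moving to the exocyclic C11=C13 position so that the α-methylene-γ-lactone appears as the ring closes. The closest known reaction types are the Nozaki–Hiyama allylation of aldehydes with 3-(bromomethyl)furan-2(5H)-ones and chromium-mediated macrocyclic allylations that give ten-membered germacrane rings. The ten-membered carbocycle C1–C10 closes by 10-exo-trig addition of C7 to the C8 carbonyl with allylic transposition (SE2') in the butenolide. C7 is set by attack on the butenolide face trans to the C5 branch on C6, the trajectory in which the tether keeps a near-anti C5–C6–C7–C8 torsion that a ten-membered ring accommodates (cis attack would eclipse these bonds), so the 6,7-trans lactone fusion should result. C8 is set by the chair: the ring-locked allyl unit has C6 trans to C13 (E-type) and C9 sits pseudo-equatorially, anti to C11 and away from the C12 carbonyl, which should give the anti carbinol (8S, 8α-OH). The step needs γ- over α-attack (inherent to allylchromium reagents), ring closure over oligomerisation (slow addition at high dilution) and no conjugation of the β,γ-unsaturated aldehyde (neutral aprotic medium, freshly made aldehyde).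

**Step 18**
Reactants: 29 (4S,6R,7R,8S)-14,15-bis(tert-butyldiphenylsilyloxy)-8-hydroxygermacra-1(10),11(13)-dien-12,6-olide; 30 methacrylic acid
Product: 31 (4S,6R,7S,8R)-14,15-bis(tert-butyldiphenylsilyloxy)-8-(methacryloyloxy)germacra-1(10),11(13)-dien-12,6-olide
Conditions: PPh3, diisopropyl azodicarboxylate, THF, 0 °C → rt
Reagents that add atoms: none
Why: Mitsunobu esterification, in which methacrylate displaces the alkoxyphosphonium at C8 by SN2 with inversion (8α-OH to 8β-ester) and installs the side chain in the same operation.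

**Step 19**
Reactants: 31 (4S,6R,7S,8R)-14,15-bis(tert-butyldiphenylsilyloxy)-8-(methacryloyloxy)germacra-1(10),11(13)-dien-12,6-olide
Product: 32 (4S,6R,7S,8R)-14,15-dihydroxy-8-(methacryloyloxy)germacra-1(10),11(13)-dien-12,6-olide (CNP0546547.2)
Conditions: HF·pyridine, pyridine, THF, 0 °C → rt
Reagents that add atoms: none
Why: Fluoride-mediated desilylation under non-basic conditions frees both primary alcohols while sparing the methacrylate and the α-methylene lactone.

**Compound list**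

1 | (R)-4-benzyl-1,3-oxazolidin-2-one | O=C1OC[C@@H](Cc2ccccc2)N1 | starting material
2 | hex-5-enoyl chloride | C=CCCCC(Cl)=O | starting material
3 | (4R)-4-benzyl-3-(hex-5-enoyl)-1,3-oxazolidin-2-one | C=CCCCC(=O)N1[C@H](Cc2ccccc2)COC1=O | intermediate
4 | tert-butyl bromoacetate | CC(C)(C)OC(=O)CBr | starting material
5 | sodium (Z)-enolate of 3 | C=CCC/C=C(\[O-])N1[C@H](Cc2ccccc2)COC1=O.[Na+] | intermediate
6 | (4R)-4-benzyl-3-[(2S)-2-(2-tert-butoxy-2-oxoethyl)hex-5-enoyl]-1,3-oxazolidin-2-one | C=CCC[C@@H](CC(=O)OC(C)(C)C)C(=O)N1[C@H](Cc2ccccc2)COC1=O | intermediate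
7 | tert-butyl (3S)-3-(hydroxymethyl)hept-6-enoate | C=CCC[C@@H](CC(=O)OC(C)(C)C)CO | intermediate
8 | (4S)-4-(but-3-en-1-yl)oxolan-2-one | C=CCC[C@@H]1COC(=O)C1 | intermediate
9 | tert-butyldimethyl(prop-2-yn-1-yloxy)silane | C#CCO[Si](C)(C)C(C)(C)C | starting material
10 | [3-(tert-butyldimethylsilyloxy)prop-1-yn-1-yl]lithium | [Li]C#CCO[Si](C)(C)C(C)(C)C | intermediate
11 | (6S)-1-(tert-butyldimethylsilyloxy)-6-(hydroxymethyl)dec-9-en-2-yn-4-one | C=CCC[C@H](CO)CC(=O)C#CCO[Si](C)(C)C(C)(C)C | intermediate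
12 | (6S)-1-(tert-butyldimethylsilyloxy)-6-[(tert-butyldiphenylsilyloxy)methyl]dec-9-en-2-yn-4-one | C=CCC[C@H](CO[Si](c1ccccc1)(c1ccccc1)C(C)(C)C)CC(=O)C#CCO[Si](C)(C)C(C)(C)C | intermediate
13 | (4R,6S)-1-(tert-butyldimethylsilyloxy)-6-[(tert-butyldiphenylsilyloxy)methyl]dec-9-en-2-yn-4-ol | C=CCC[C@H](CO[Si](c1ccccc1)(c1ccccc1)C(C)(C)C)C[C@@H](O)C#CCO[Si](C)(C)C(C)(C)C | intermediate
14 | (4S,6R)-9-(tert-butyldimethylsilyloxy)-4-[(tert-butyldiphenylsilyloxy)methyl]-6-hydroxynon-7-ynal | O=CCC[C@H](CO[Si](c1ccccc1)(c1ccccc1)C(C)(C)C)C[C@@H](O)C#CCO[Si](C)(C)C(C)(C)C | intermediate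
15 | triethyl phosphonoacetate | CCOC(=O)CP(=O)(OCC)OCC | starting material
16 | (2-bromoethoxy)(tert-butyl)dimethylsilane | BrCCO[Si](C)(C)C(C)(C)C | starting material
17 | sodium salt of triethyl phosphonoacetate | CCOC(=O)[CH-]P(=O)(OCC)OCC.[Na+] | intermediate
18 | ethyl 4-(tert-butyldimethylsilyloxy)-2-(diethoxyphosphoryl)butanoate (racemic) | CCOC(=O)C(CCO[Si](C)(C)C(C)(C)C)P(=O)(OCC)OCC | intermediate
19 | ethyl (2E,6S,8R)-11-(tert-butyldimethylsilyloxy)-2-[2-(tert-butyldimethylsilyloxy)ethyl]-6-[(tert-butyldiphenylsilyloxy)methyl]-8-hydroxyundec-2-en-9-ynoate | CC(C)(C)[Si](C)(C)OCC/C(C(=O)OCC)=C\CC[C@H](CO[Si](c1ccccc1)(c1ccccc1)C(C)(C)C)C[C@@H](O)C#CCO[Si](C)(C)C(C)(C)C | intermediate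
20 | (2E,6S,8R)-11-(tert-butyldimethylsilyloxy)-2-[2-(tert-butyldimethylsilyloxy)ethyl]-6-[(tert-butyldiphenylsilyloxy)methyl]undec-2-en-9-yne-1,8-diol | CC(C)(C)[Si](C)(C)OCC/C(CO)=C\CC[C@H](CO[Si](c1ccccc1)(c1ccccc1)C(C)(C)C)C[C@@H](O)C#CCO[Si](C)(C)C(C)(C)C | intermediate
21 | (2E,6S,8R)-1-(tert-butyldiphenylsilyloxy)-11-(tert-butyldimethylsilyloxy)-2-[2-(tert-butyldimethylsilyloxy)ethyl]-6-[(tert-butyldiphenylsilyloxy)methyl]undec-2-en-9-yn-8-ol | CC(C)(C)[Si](C)(C)OCC/C(CO[Si](c1ccccc1)(c1ccccc1)C(C)(C)C)=C\CC[C@H](CO[Si](c1ccccc1)(c1ccccc1)C(C)(C)C)C[C@@H](O)C#CCO[Si](C)(C)C(C)(C)C | intermediate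
22 | sodium cyclic alkoxy(vinyl)bis(2-methoxyethoxy)aluminate of 21 (Al on C11, O on C6) | CC(C)(C)[Si](C)(C)OCC/C(CO[Si](c1ccccc1)(c1ccccc1)C(C)(C)C)=C\CC[C@H](CO[Si](c1ccccc1)(c1ccccc1)C(C)(C)C)C[C@H]1O[Al-](OCCOC)(OCCOC)C(CO[Si](C)(C)C(C)(C)C)=C1.[Na+] | intermediate
23 | (2E,6S,8R,9Z)-1-(tert-butyldiphenylsilyloxy)-11-(tert-butyldimethylsilyloxy)-2-[2-(tert-butyldimethylsilyloxy)ethyl]-6-[(tert-butyldiphenylsilyloxy)methyl]-10-iodoundeca-2,9-dien-8-ol | CC(C)(C)[Si](C)(C)OCC/C(CO[Si](c1ccccc1)(c1ccccc1)C(C)(C)C)=C\CC[C@H](CO[Si](c1ccccc1)(c1ccccc1)C(C)(C)C)C[C@@H](O)/C=C(\I)CO[Si](C)(C)C(C)(C)C | intermediate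
24 | (5R)-3-[(tert-butyldimethylsilyloxy)methyl]-5-[(2S,5E)-8-(tert-butyldimethylsilyloxy)-2,6-bis[(tert-butyldiphenylsilyloxy)methyl]oct-5-en-1-yl]furan-2(5H)-one | CC(C)(C)[Si](C)(C)OCC/C(CO[Si](c1ccccc1)(c1ccccc1)C(C)(C)C)=C\CC[C@H](CO[Si](c1ccccc1)(c1ccccc1)C(C)(C)C)C[C@H]1OC(=O)C(CO[Si](C)(C)C(C)(C)C)=C1 | intermediate
25 | (5R)-3-(hydroxymethyl)-5-[(2S,5E)-8-hydroxy-2,6-bis[(tert-butyldiphenylsilyloxy)methyl]oct-5-en-1-yl]furan-2(5H)-one | OCC/C(CO[Si](c1ccccc1)(c1ccccc1)C(C)(C)C)=C\CC[C@H](CO[Si](c1ccccc1)(c1ccccc1)C(C)(C)C)C[C@H]1OC(=O)C(CO)=C1 | intermediate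
26 | (5R)-3-(bromomethyl)-5-[(2S,5E)-8-hydroxy-2,6-bis[(tert-butyldiphenylsilyloxy)methyl]oct-5-en-1-yl]furan-2(5H)-one | OCC/C(CO[Si](c1ccccc1)(c1ccccc1)C(C)(C)C)=C\CC[C@H](CO[Si](c1ccccc1)(c1ccccc1)C(C)(C)C)C[C@H]1OC(=O)C(CBr)=C1 | intermediate
27 | (3E,7S)-8-[(2R)-4-(bromomethyl)-5-oxo-2,5-dihydrofuran-2-yl]-3,7-bis[(tert-butyldiphenylsilyloxy)methyl]oct-3-enal | O=CC/C(CO[Si](c1ccccc1)(c1ccccc1)C(C)(C)C)=C\CC[C@H](CO[Si](c1ccccc1)(c1ccccc1)C(C)(C)C)C[C@H]1OC(=O)C(CBr)=C1 | intermediate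
28 | allylchromium dichloride derived from 27 (CrCl2 on C13) | O=CC/C(CO[Si](c1ccccc1)(c1ccccc1)C(C)(C)C)=C\CC[C@H](CO[Si](c1ccccc1)(c1ccccc1)C(C)(C)C)C[C@H]1OC(=O)C(C[Cr](Cl)Cl)=C1 | intermediate
29 | (4S,6R,7R,8S)-14,15-bis(tert-butyldiphenylsilyloxy)-8-hydroxygermacra-1(10),11(13)-dien-12,6-olide (8α-OH, H-7α, H-6β, C15 β) | O[C@H]1C/C(CO[Si](c3ccccc3)(c3ccccc3)C(C)(C)C)=C\CC[C@H](CO[Si](c3ccccc3)(c3ccccc3)C(C)(C)C)C[C@H]2OC(=O)C(=C)[C@H]12 | intermediate
30 | methacrylic acid | C=C(C)C(=O)O | starting material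
31 | (4S,6R,7S,8R)-14,15-bis(tert-butyldiphenylsilyloxy)-8-(methacryloyloxy)germacra-1(10),11(13)-dien-12,6-olide (8β-ester) | C=C(C)C(=O)O[C@@H]1C/C(CO[Si](c3ccccc3)(c3ccccc3)C(C)(C)C)=C\CC[C@H](CO[Si](c3ccccc3)(c3ccccc3)C(C)(C)C)C[C@H]2OC(=O)C(=C)[C@H]12 | intermediate
32 | (4S,6R,7S,8R)-14,15-dihydroxy-8-(methacryloyloxy)germacra-1(10),11(13)-dien-12,6-olide | C=C(C)C(=O)O[C@@H]1C/C(CO)=C\CC[C@H](CO)C[C@H]2OC(=O)C(=C)[C@H]12 | target

**Step count and risks**

Total step count: 19. Longest linear sequence: 18 steps (steps 1–7 and 9–19; step 8 is the side branch).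

Steps most likely to fail:

Step 17. The tether may force the aldehyde to react through its other face (C9 pseudo-axial or a non-chair arrangement), so that the C8 epimer forms in place of 29. The fallback keeps the ring closure and changes the endgame. Setting out from 27, the cyclisation product is then the (4S,6R,7R,8R)-8β-alcohol F1. It is acylated with retention (methacrylic anhydride, Et3N, DMAP, CH2Cl2, 0 °C) and comes back to the route at 31, so the invertive step is not needed.

Step 18. The hindered, ring-embedded alkoxyphosphonium may eliminate toward C9 or C7 (diene formation) or resist displacement. The fallback sets out from 29 and replaces inversion by an oxidation–reduction sequence. Dess–Martin periodinane with NaHCO3 gives the C8 ketone F2. Luche reduction (NaBH4, CeCl3·7H2O, MeOH, −78 °C) should deliver hydride from the α-face, syn to H-7 and away from C11, to give the 8β-alcohol F1 (the same compound as in the first fallback). Acylation with methacrylic anhydride and DMAP then comes back to the route at 31.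

Step 12. The vinylalanate carries a silyloxy group on the adjacent carbon and may lose it by β-elimination (allene formation), or the hydride may attack silyl ethers. The fallback sets out from 21 and uses ruthenium-catalysed trans-hydrosilylation ([Cp*Ru(MeCN)3]PF6, Et3SiH, CH2Cl2, 0 °C), which places silicon on the alkyne carbon distal to the free hydroxyl and gives the (Z)-vinylsilane F3. Iododesilylation with retention (N-iodosuccinimide, 2,6-lutidine, (CF3)2CHOH, 0 °C) comes back to the route at 23.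

Further compounds
F1 | step 17 | (4S,6R,7R,8R)-14,15-bis(tert-butyldiphenylsilyloxy)-8-hydroxygermacra-1(10),11(13)-dien-12,6-olide (8β-OH) | O[C@@H]1C/C(CO[Si](c3ccccc3)(c3ccccc3)C(C)(C)C)=C\CC[C@H](CO[Si](c3ccccc3)(c3ccccc3)C(C)(C)C)C[C@H]2OC(=O)C(=C)[C@H]12
F2 | step 18 | (4S,6R,7S)-14,15-bis(tert-butyldiphenylsilyloxy)-8-oxogermacra-1(10),11(13)-dien-12,6-olide | O=C1C/C(CO[Si](c3ccccc3)(c3ccccc3)C(C)(C)C)=C\CC[C@H](CO[Si](c3ccccc3)(c3ccccc3)C(C)(C)C)C[C@H]2OC(=O)C(=C)[C@H]12
F3 | step 12 | (2E,6S,8R,9Z)-1-(tert-butyldiphenylsilyloxy)-11-(tert-butyldimethylsilyloxy)-2-[2-(tert-butyldimethylsilyloxy)ethyl]-6-[(tert-butyldiphenylsilyloxy)methyl]-10-(triethylsilyl)undeca-2,9-dien-8-ol | CC(C)(C)[Si](C)(C)OCC/C(CO[Si](c1ccccc1)(c1ccccc1)C(C)(C)C)=C\CC[C@H](CO[Si](c1ccccc1)(c1ccccc1)C(C)(C)C)C[C@@H](O)/C=C(\[Si](CC)(CC)CC)CO[Si](C)(C)C(C)(C)C
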